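## Structural features

The target is a biflavone made of two 2-aryl-4H-chromen-4-ones: unit 1 is a 5-hydroxy-7-methoxyflavone and unit 2 is a 5,7,4'-trihydroxyflavone. The units are joined by a single carbon–carbon bond between C3 of ring C of unit 2 and C3' of ring B of unit 1, ortho to the C4' hydroxyl, so ring C of unit 2 is a 2,3-diarylpyranone. All six rings are benzene rings or γ-pyranones and there is no stereocentre, so no stereocentres stand next to each other; the C3–C3' axis, flanked by the C2 aryl group, the C4 carbonyl and the C4' oxygen, carries no descriptor in the target. The fragile parts are the five free phenols (two on an electron-rich phloroglucinol-type ring that is easily oxidised or attacked by electrophiles), the two pyranones, which are vinylogous esters that strong nucleophiles open, and the single methyl ether, which must outlive the unmasking of every other oxygen. The real difficulty is not ring construction but telling six phenolic oxygens apart, since only O7 of unit 1 is methylated while its neighbour O5 is free, together with the crowded C3–C3' bond. The key step exploits the mirror plane that ring A of unit 1 has through C4a and C7 as long as ring C is open: the two oxygens ortho to C4a are equivalent, one becomes O1 and the other the C5 hydroxyl. The same thinking serves unit 2, whose ring A comes from threefold symmetric phloroglucinol, and the crowded biaryl bond is carried from the start as the benzylic carbon of an arylacetonitrile.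

## Logic of the disconnections

24 to 23. The four O–isopropyl bonds on O5, O7 and O4' of unit 2 and on O4' of unit 1 are cut. The last step then only unmasks, and 23 has a single free phenol that is hydrogen-bonded to the C4 carbonyl and inert. The demand on the forward step is a dealkylating Lewis acid that removes secondary alkyl ethers but leaves the non-chelated O7–CH3 bond of unit 1 alone.

23 to 19, 20 and 14. The bonds C4a–C4, C4–C3 and O1–C2 of ring C of unit 1 are cut, which takes out the carbonyl carbon as 20 and leaves an aryl iodide and a terminal alkyne. The cut is made here because 19 is mirror-symmetric, so the ring A pattern (O7 methylated, O5 free) needs neither a protecting group nor a regiochemical decision. The gain is one ring and three skeletal bonds in a single operation that joins the two halves. The demand is that carbonylation precedes alkyne coupling and that the oxygen closes to the six-membered ring; both are met through the intermediates 21 and 22.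

19 to 18, 16 and 15. The C–I bond is cut at the carbon between the two oxygens. Electrophilic iodination of 15 would not distinguish this carbon from the two between a hydroxyl and the methyl ether, so the iodine is placed by directed metalation of the bis-acetal 16 through 17. The demand is lithiation between the two acetal oxygens and an acetal cleavage mild enough to keep the iodine on the very electron-rich ring.

14 to 13 and 12. The C(sp)–C(sp2) bond at the future C1' of unit 1 is cut. The alkyne is introduced only after all acid and base chemistry on the fragment is done, and the bromine it replaces is inert until then. The demand is a coupling catalyst able to activate an electron-rich para-alkoxy aryl bromide; a silyl cap prevents double coupling.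

12 to 7 and 8. The bonds O1–C2 and C2–C3 of ring C of unit 2 are cut, through 11, 10 and 9. The crowded C3–C3' biaryl bond is thereby never made by coupling: it is already present as the benzylic CH2 of 7. The demand is an intramolecular acyl shift onto a hindered enolate, followed by loss of water.

7 to 6, 3 and 4. Two O–isopropyl bonds are cut first; the third hydroxyl stays free in the forward direction because it is chelated to the ketone. The aryl–acyl bond (C4–C4a of unit 2) is then cut, through 5. Because 4 is threefold symmetric, the acylation has no regiochemistry. The demand is a mono-acylation under conditions that spare the aryl isopropyl ether, which is why a nitrile and a protic acid are used rather than a carboxylic acid and a boron or aluminium halide.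

3 to 2 and 1. The C–Br bond para to the ether oxygen (the future C1' of unit 1) and the O–isopropyl bond are cut. This leads back to a commercial phenol; the demand is only para-selective halogenation of an alkoxyarene.

## Other disconnections considered

Alternative 1: The cut runs through ring B of unit 1 at C2'–C3' and C1'–C6'. In the forward step the silyloxydiene A1 (the 2-silyloxybutadiene attached through its C1 to C3 of protected unit 2) and the alkyne A2 (2-ethynyl-5-isopropoxy-7-methoxychromen-4-one) would undergo a (4+2) cycloaddition, and DDQ in the same flask would aromatise the cyclohexadiene to A3.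
- In its favour: the crowded aryl–pyranone bond comes from ring construction; two finished chromones are joined late; and frontier-orbital control of a 2-silyloxydiene with an electron-poor alkyne predicts the required para relation between the silyloxy carbon and the chromonyl-bearing carbon.
- Against it: the bonding terminus of A1 carries the bulky chromonyl group, so the s-cis conformer is strained and the cycloaddition is expected to be slow. The silyl enol ether is sensitive to hydrolysis and A2 is a reactive Michael acceptor. Ring A of A2 needs O5 and O7 differentiated by stepwise alkylation, which the chosen plan gets from symmetry.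
- Comparison: on structure it is the weaker plan for ring A of unit 1 and the equal of the chosen plan for the biaryl bond, which neither makes by cross-coupling. On mechanism a concerted cycloaddition plus oxidation replaces a catalytic carbonylation plus addition–elimination. On step economy it is estimated to be longer, because A1 and A2 each need several steps and A3 carries a fifth protecting group. It is the better plan in avoiding carbon monoxide and an acid-sensitive iodophenol.

Alternative 2: The cut is at C4–C4a and O1–C2 of unit 2. Heating 4 with the α-aryl β-ketoester A4 (racemic, its aryl group being the whole protected unit 1) would expel methanol to an aroylketene that acylates a ring carbon of 4, and the neighbouring hydroxyl would condense on the aryl ketone to give A5.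
- In its favour: 4 is threefold symmetric, ring A of unit 2 needs no protection, only three isopropyl ethers remain, and no metal or gas is involved.
- Against it: the temperature needed for ketene formation invites retro-Claisen cleavage, decarboxylation and closure through the ketone to a coumarin. The hindered aryl ketone must condense with a phenol. Excess 4 is needed to avoid double annulation. Unit 1 must be finished first with O5 and O7 differentiated.
- Comparison: it uses the same symmetry argument as the chosen plan and is its equal on that point, but it applies symmetry to the ring whose oxygens all end free, where it solves less. It is the better plan on protecting-group count at unit 2 and in avoiding carbon monoxide. On step economy it is judged similar or slightly longer, because A4 needs an arylacetate handle on a completed unit 1 and a Claisen aroylation.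

Alternative 3: The cut is at C4–C4a of unit 1, after O1–C2 has been made by adding the phenol A6 (3,5-dimethoxyphenol) to a propiolate derived from 14. In the forward step the (Z)-acid A7 would be activated with trifluoroacetic anhydride and would acylate the ortho carbon of its dimethoxyphenyl ether to give A8.
- In its favour: A6 is mirror-symmetric, so both ortho carbons are equivalent. An intramolecular Friedel–Crafts acylation of such an electron-rich ring is dependable. The final BCl3 treatment would remove the chelated C5 methyl ether together with the isopropyl ethers.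
- Against it: three operations (carboxylation of 14, conjugate addition with control of olefin geometry, saponification) are needed before the closure, where the chosen plan needs one. The mixed anhydride may acylate C6 or C8 of the electron-rich ring A of unit 2. The distinction between O5 and O7 rests on a selective demethylation and is not built in.
- Comparison: it is the equal of the chosen plan in exploiting the same mirror plane and in the length of the endgame. It is the better plan in avoiding the sensitive diol 19 and pressurised 20. It is the weaker plan in step economy before the ring closure.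

Key step: step 11

Assumption: the C3–C3' axis is treated as configurationally undefined, since the target carries no stereo descriptor; no stereo element has to be set.
Remark: 14, 19 and 23 were checked atom by atom against 24 (ethynyl para to the isopropoxy group of ring B, unit 2 ortho to it, iodine between the two hydroxyls); they are consistent and are used without change.
Remark: nitrile 1 is used in place of the corresponding arylacetic acid so that the aryl ketone of unit 2 can be made under protic Hoesch conditions, which spare the aryl isopropyl ether.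

## Route

Step 1
Reactants: 1 2-(2-hydroxyphenyl)acetonitrile
Product: 2 2-(2-isopropoxyphenyl)acetonitrile
Conditions: i-PrBr, K2CO3, DMF, 60 °C
Reagents that add atoms: 2-bromopropane, CC(C)Br
Why: Williamson ether synthesis: carbonate forms the phenoxide, which is alkylated by the secondary bromide in DMF; the benzylic nitrile is too weakly acidic for carbonate, so C-alkylation should not compete.

Step 2
Reactants: 2 2-(2-isopropoxyphenyl)acetonitrile
Product: 3 2-(5-bromo-2-isopropoxyphenyl)acetonitrile
Conditions: NBS, MeCN, 0 °C to rt
Reagents that add atoms: N-bromosuccinimide, O=C1CCC(=O)N1Br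
Why: Electrophilic aromatic bromination: the alkoxy group directs para, which is C5 of this ring and the future C1' of unit 1; ionic conditions in the dark leave the benzylic CH2 untouched.

Step 3
Reactants: 3 2-(5-bromo-2-isopropoxyphenyl)acetonitrile; 4 phloroglucinol
Product: 6 2-(5-bromo-2-isopropoxyphenyl)-1-(2,4,6-trihydroxyphenyl)ethan-1-one, via ketiminium chloride 5 (not isolated)
Conditions: HCl (g), ZnCl2, Et2O, 0 °C; then H2O, reflux
Reagents that add atoms: water, O
Why: Hoesch reaction: the nitrilium species formed from 3 with HCl and ZnCl2 acylates one carbon of the threefold symmetric 4, the ketiminium salt 5 separates and deactivates the ring against a second acylation, and hot water hydrolyses it to the ketone. No boron or aluminium halide is present, so the aryl isopropyl ether should survive.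

Step 4
Reactants: 6 2-(5-bromo-2-isopropoxyphenyl)-1-(2,4,6-trihydroxyphenyl)ethan-1-one
Product: 7 2-(5-bromo-2-isopropoxyphenyl)-1-(2-hydroxy-4,6-diisopropoxyphenyl)ethan-1-one
Conditions: i-PrBr (2.5 equiv), K2CO3, DMF, 50 °C
Reagents that add atoms: 2-bromopropane, CC(C)Br
Why: Chelation-controlled Williamson etherification: the para hydroxyl and one ortho hydroxyl are alkylated, whereas the last ortho hydroxyl is held in a hydrogen bond to the ketone and should resist the hindered secondary bromide.

Step 5
Reactants: 7 2-(5-bromo-2-isopropoxyphenyl)-1-(2-hydroxy-4,6-diisopropoxyphenyl)ethan-1-one; 8 4-isopropoxybenzoic acid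
Product: 12 3-(5-bromo-2-isopropoxyphenyl)-5,7-diisopropoxy-2-(4-isopropoxyphenyl)-4H-chromen-4-one, via 4-isopropoxybenzoyl chloride 9 (not isolated), via O-aroyl ester 10 (not isolated), via 1,3-diketone 11 (not isolated)
Conditions: 8, (COCl)2, DMF (cat.), CH2Cl2, rt, evaporate; then 7, K2CO3, acetone, reflux; then TsOH·H2O (cat.), toluene, 80 °C
Reagents that add atoms: none
Why: Acid chloride formation, O-aroylation, Baker–Venkataraman acyl shift to the benzylic enolate and cyclodehydration, the classical route from a 2-hydroxydeoxybenzoin to a 2,3-diarylchromone. The benzylic CH2 is acidic enough for carbonate and the acid finish completes the loss of water; the crowded C3–aryl bond is already present in 7, so nothing has to be coupled.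

Step 6
Reactants: 12 3-(5-bromo-2-isopropoxyphenyl)-5,7-diisopropoxy-2-(4-isopropoxyphenyl)-4H-chromen-4-one
Product: 13 5,7-diisopropoxy-2-(4-isopropoxyphenyl)-3-{2-isopropoxy-5-[(trimethylsilyl)ethynyl]phenyl}-4H-chromen-4-one
Conditions: TMS-acetylene, Pd(PhCN)2Cl2 (3 mol %), [HP(t-Bu)3]BF4 (6 mol %), CuI (2 mol %), i-Pr2NH, dioxane, 40 °C
Reagents that add atoms: ethynyltrimethylsilane, C#C[Si](C)(C)C
Why: Sonogashira coupling: the bulky electron-rich phosphine lets zerovalent palladium insert into the electron-rich but unhindered para-alkoxy aryl bromide at mild temperature, and the silyl cap prevents double coupling.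

Step 7
Reactants: 13 5,7-diisopropoxy-2-(4-isopropoxyphenyl)-3-{2-isopropoxy-5-[(trimethylsilyl)ethynyl]phenyl}-4H-chromen-4-one
Product: 14 3-(5-ethynyl-2-isopropoxyphenyl)-5,7-diisopropoxy-2-(4-isopropoxyphenyl)-4H-chromen-4-one
Conditions: K2CO3 (0.2 equiv), MeOH/THF, rt
Reagents that add atoms: none
Why: Base-catalysed methanolysis of the C(sp)–Si bond; catalytic carbonate at room temperature should not open the fully substituted pyranone.

Step 8
Reactants: 15 5-methoxyresorcinol
Product: 16 1-methoxy-3,5-bis(methoxymethoxy)benzene
Conditions: MOMCl, i-Pr2NEt, CH2Cl2, 0 °C to rt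
Reagents that add atoms: chloromethyl methyl ether, COCCl
Why: O-alkylation of both phenols by the α-chloro ether with a hindered amine as base; the two acetals are the directing groups for the next step and keep the mirror symmetry.

Step 9
Reactants: 16 1-methoxy-3,5-bis(methoxymethoxy)benzene
Product: 18 2-iodo-5-methoxy-1,3-bis(methoxymethoxy)benzene, via aryllithium 17 (not isolated)
Conditions: n-BuLi, THF, 0 °C; then I2, THF, −78 °C to rt
Reagents that add atoms: iodine, II
Why: Directed ortho-metalation: the carbon between the two chelating acetal oxygens is the most acidic and best coordinated site, and iodine traps the aryllithium there.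

Step 10
Reactants: 18 2-iodo-5-methoxy-1,3-bis(methoxymethoxy)benzene
Product: 19 2-iodo-5-methoxybenzene-1,3-diol
Conditions: HCl (1.25 M in MeOH), 0 °C to rt, dark; used at once
Reagents that add atoms: none
Why: Acid-catalysed transacetalisation of the two aryl methoxymethyl ethers to methanol; dilute acid, low temperature and exclusion of light are chosen to avoid ipso-protonation and loss of iodine from the electron-rich ring.

Step 11
Reactants: 19 2-iodo-5-methoxybenzene-1,3-diol; 20 carbon monoxide; 14 3-(5-ethynyl-2-isopropoxyphenyl)-5,7-diisopropoxy-2-(4-isopropoxyphenyl)-4H-chromen-4-one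
Product: 23 5-hydroxy-7-methoxy-2-{4-isopropoxy-3-[5,7-diisopropoxy-2-(4-isopropoxyphenyl)-4-oxo-4H-chromen-3-yl]phenyl}-4H-chromen-4-one, via ynone 21 (not isolated), via enaminone 22 (not isolated)
Conditions: 20 (5 bar), PdCl2(PPh3)2 (5 mol %), Et2NH/DMF, 90 °C
Reagents that add atoms: none
Why: Zerovalent palladium, formed in the flask from PdCl2(PPh3)2, should insert into the C–I bond of 19; 20 then inserts to give the aroyl complex of divalent palladium, and amine-assisted transfer of the acetylide of 14 followed by reductive elimination gives ynone 21 (C4a–C4 and C4–C3). Diethylamine adds in conjugate fashion to 21 to give enaminone 22, and one of the two equivalent ortho hydroxyls displaces the amine by addition–elimination (O1–C2), closing ring C of unit 1 in a net 6-endo mode. The closest known reaction type is the palladium-catalysed carbonylative Sonogashira annulation of ortho-iodophenols with terminal alkynes to flavones. No stereocentre is formed. Three selectivities are needed: carbonylation before coupling, which CO pressure and the absence of copper favour; six-membered flavone over five-membered aurone, which the enaminone secures because the oxygen then attacks the β-carbon; and the ring A pattern, which the mirror plane of 19 through C4a and C7 secures because closure through either hydroxyl gives the same 5-hydroxy-7-methoxy product. The hydroxyl that does not close ends as the hydrogen-bonded C5 hydroxyl, so this ring needs no protecting group.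

Step 12
Reactants: 23 5-hydroxy-7-methoxy-2-{4-isopropoxy-3-[5,7-diisopropoxy-2-(4-isopropoxyphenyl)-4-oxo-4H-chromen-3-yl]phenyl}-4H-chromen-4-one
Product: 24 5-hydroxy-7-methoxy-2-{4-hydroxy-3-[5,7-dihydroxy-2-(4-hydroxyphenyl)-4-oxo-4H-chromen-3-yl]phenyl}-4H-chromen-4-one
Conditions: BCl3 (1 M in CH2Cl2, 10 equiv), CH2Cl2, −78 °C to rt; then MeOH, H2O
Reagents that add atoms: none
Why: Lewis acid dealkylation of aryl isopropyl ethers: BCl3 coordinates to the ether oxygens and chloride removes the secondary alkyl groups as 2-chloropropane, fastest at the chelated C5 oxygen of unit 2. The non-chelated methyl ether on C7 of unit 1 is not expected to be cleaved by BCl3 at or below room temperature, and the free C5 hydroxyl only forms a borate that the methanol quench breaks.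

## Compound list

1 | 2-(2-hydroxyphenyl)acetonitrile | N#CCc1ccccc1O | starting material
2 | 2-(2-isopropoxyphenyl)acetonitrile | N#CCc1ccccc1OC(C)C | intermediate
3 | 2-(5-bromo-2-isopropoxyphenyl)acetonitrile | N#CCc1cc(Br)ccc1OC(C)C | intermediate
4 | phloroglucinol (benzene-1,3,5-triol) | Oc1cc(O)cc(O)c1 | starting material
5 | 2-(5-bromo-2-isopropoxyphenyl)-1-(2,4,6-trihydroxyphenyl)ethan-1-iminium chloride | [Cl-].[NH2+]=C(Cc1cc(Br)ccc1OC(C)C)c1c(O)cc(O)cc1O | intermediate
6 | 2-(5-bromo-2-isopropoxyphenyl)-1-(2,4,6-trihydroxyphenyl)ethan-1-one | O=C(Cc1cc(Br)ccc1OC(C)C)c1c(O)cc(O)cc1O | intermediate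
7 | 2-(5-bromo-2-isopropoxyphenyl)-1-(2-hydroxy-4,6-diisopropoxyphenyl)ethan-1-one | O=C(Cc1cc(Br)ccc1OC(C)C)c1c(O)cc(OC(C)C)cc1OC(C)C | intermediate
8 | 4-isopropoxybenzoic acid | CC(C)Oc1ccc(C(=O)O)cc1 | starting material
9 | 4-isopropoxybenzoyl chloride | CC(C)Oc1ccc(C(=O)Cl)cc1 | intermediate
10 | 2-[(5-bromo-2-isopropoxyphenyl)acetyl]-3,5-diisopropoxyphenyl 4-isopropoxybenzoate | O=C(Cc1cc(Br)ccc1OC(C)C)c1c(OC(=O)c2ccc(OC(C)C)cc2)cc(OC(C)C)cc1OC(C)C | intermediate
11 | 2-(5-bromo-2-isopropoxyphenyl)-1-(2-hydroxy-4,6-diisopropoxyphenyl)-3-(4-isopropoxyphenyl)propane-1,3-dione (racemic, enolisable) | O=C(c1ccc(OC(C)C)cc1)C(c1cc(Br)ccc1OC(C)C)C(=O)c1c(O)cc(OC(C)C)cc1OC(C)C | intermediate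
12 | 3-(5-bromo-2-isopropoxyphenyl)-5,7-diisopropoxy-2-(4-isopropoxyphenyl)-4H-chromen-4-one | Brc1ccc(OC(C)C)c(-c2c(-c3ccc(OC(C)C)cc3)oc3cc(OC(C)C)cc(OC(C)C)c3c2=O)c1 | intermediate
13 | 5,7-diisopropoxy-2-(4-isopropoxyphenyl)-3-{2-isopropoxy-5-[(trimethylsilyl)ethynyl]phenyl}-4H-chromen-4-one | C[Si](C)(C)C#Cc1ccc(OC(C)C)c(-c2c(-c3ccc(OC(C)C)cc3)oc3cc(OC(C)C)cc(OC(C)C)c3c2=O)c1 | intermediate
14 | 3-(5-ethynyl-2-isopropoxyphenyl)-5,7-diisopropoxy-2-(4-isopropoxyphenyl)-4H-chromen-4-one | C#Cc1ccc(OC(C)C)c(-c2c(-c3ccc(OC(C)C)cc3)oc3cc(OC(C)C)cc(OC(C)C)c3c2=O)c1 | intermediate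
15 | 5-methoxyresorcinol (5-methoxybenzene-1,3-diol) | COc1cc(O)cc(O)c1 | starting material
16 | 1-methoxy-3,5-bis(methoxymethoxy)benzene | COCOc1cc(OC)cc(OCOC)c1 | intermediate
17 | [4-methoxy-2,6-bis(methoxymethoxy)phenyl]lithium | [Li]c1c(OCOC)cc(OC)cc1OCOC | intermediate
18 | 2-iodo-5-methoxy-1,3-bis(methoxymethoxy)benzene | COCOc1cc(OC)cc(OCOC)c1I | intermediate
19 | 2-iodo-5-methoxybenzene-1,3-diol | COc1cc(O)c(I)c(O)c1 | intermediate
20 | carbon monoxide | [C-]#[O+] | starting material
21 | 1-(2,6-dihydroxy-4-methoxyphenyl)-3-{4-isopropoxy-3-[5,7-diisopropoxy-2-(4-isopropoxyphenyl)-4-oxo-4H-chromen-3-yl]phenyl}prop-2-yn-1-one | COc1cc(O)c(C(=O)C#Cc2ccc(OC(C)C)c(-c3c(-c4ccc(OC(C)C)cc4)oc4cc(OC(C)C)cc(OC(C)C)c4c3=O)c2)c(O)c1 | intermediate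
22 | 3-(diethylamino)-1-(2,6-dihydroxy-4-methoxyphenyl)-3-{4-isopropoxy-3-[5,7-diisopropoxy-2-(4-isopropoxyphenyl)-4-oxo-4H-chromen-3-yl]phenyl}prop-2-en-1-one (olefin geometry not fixed) | COc1cc(O)c(C(=O)C=C(N(CC)CC)c2ccc(OC(C)C)c(-c3c(-c4ccc(OC(C)C)cc4)oc4cc(OC(C)C)cc(OC(C)C)c4c3=O)c2)c(O)c1 | intermediate
23 | 5-hydroxy-7-methoxy-2-{4-isopropoxy-3-[5,7-diisopropoxy-2-(4-isopropoxyphenyl)-4-oxo-4H-chromen-3-yl]phenyl}-4H-chromen-4-one | COc1cc(O)c2c(=O)cc(-c3ccc(OC(C)C)c(-c4c(-c5ccc(OC(C)C)cc5)oc5cc(OC(C)C)cc(OC(C)C)c5c4=O)c3)oc2c1 | intermediate
24 | 5-hydroxy-7-methoxy-2-{4-hydroxy-3-[5,7-dihydroxy-2-(4-hydroxyphenyl)-4-oxo-4H-chromen-3-yl]phenyl}-4H-chromen-4-one | COc1cc(O)c2c(=O)cc(-c3ccc(O)c(-c4c(-c5ccc(O)cc5)oc5cc(O)cc(O)c5c4=O)c3)oc2c1 | target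

## Step count and least certain steps

Total step count: 12. Longest linear sequence: 9 steps (steps 1 to 7, then 11 and 12, from 1); the iodide branch (steps 8 to 10) joins at step 11.

**Step 11 (key step).** What may go wrong:
- slow oxidative addition into a hindered C–I bond flanked by two oxygens on a very electron-rich ring;
- capture of the aroylpalladium by diethylamine (aminocarbonylation) before the acetylide arrives;
- coupling without carbonylation followed by closure to a benzofuran;
- reductive loss of iodine.

Fallback, from 16 and 14, returning at 23: 16 is lithiated to 17 as in step 9 and quenched with DMF to give 4-methoxy-2,6-bis(methoxymethoxy)benzaldehyde F1. The acetylide of 14 (LiN(SiMe3)2, THF, −78 °C) is added to F1 to give the racemic propargylic alcohol F2. MnO2 in CH2Cl2 oxidises F2 to the bis-acetal ynone F3. HCl in MeOH removes both acetals to give 21, and diethylamine in ethanol closes the ring through 22 to 23. This builds the same three bonds without palladium or carbon monoxide and keeps the symmetry argument.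

**Step 9.** What may go wrong: competing lithiation between an acetal oxygen and the methyl ether oxygen, which would place iodine at the unsymmetrical position, and partial double lithiation. Fallback, from 4, returning at 23: mono-iodination of the threefold symmetric 4 (I2, NaHCO3, THF/H2O, 0 °C) gives 2-iodobenzene-1,3,5-triol F4, in which every ring position is equivalent. Carbonylative annulation of F4 with 20 and 14 under the conditions of step 11 gives the 5,7-dihydroxyflavone F5. Methylation of the non-chelated C7 hydroxyl (MeI, 1 equiv, K2CO3, acetone) gives 23. This replaces steps 8 to 10 and moves the methyl group to the end, where chelation of the C5 hydroxyl provides the selectivity.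

**Step 10.** What may go wrong: acid-promoted ipso-protonation with loss or migration of iodine, and oxidation of the free iodo-diol during isolation. Fallback, from 15, returning at 19: 15 is converted to the bis[2-(trimethylsilyl)ethoxymethyl] ether F6 (SEMCl, i-Pr2NEt, CH2Cl2). F6 is lithiated and iodinated as in step 9 to the iodide F7. Fluoride (Bu4NF, THF, 50 °C) then frees both phenols under non-acidic conditions to give 19.

**Step 5.** What may go wrong: incomplete acyl transfer onto the enolate of a ketone flanked by two ortho substituents, hydrolysis of ester 10 back to 7, and stalled dehydration. Fallback, from 7, returning at 12: condensation of 7 with commercial 4-isopropoxybenzaldehyde (piperidine, EtOH, reflux; aldol condensation, then oxa-Michael closure) gives the racemic trans-2,3-diarylchroman-4-one F8. Dehydrogenation of F8 with DDQ in dioxane at reflux gives 12.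

## Further compounds

F1 | step 11 | 4-methoxy-2,6-bis(methoxymethoxy)benzaldehyde | COCOc1cc(OC)cc(OCOC)c1C=O
F2 | step 11 | 3-{4-isopropoxy-3-[5,7-diisopropoxy-2-(4-isopropoxyphenyl)-4-oxo-4H-chromen-3-yl]phenyl}-1-[4-methoxy-2,6-bis(methoxymethoxy)phenyl]prop-2-yn-1-ol (racemic) | COCOc1cc(OC)cc(OCOC)c1C(O)C#Cc1ccc(OC(C)C)c(-c2c(-c3ccc(OC(C)C)cc3)oc3cc(OC(C)C)cc(OC(C)C)c3c2=O)c1
F3 | step 11 | 3-{4-isopropoxy-3-[5,7-diisopropoxy-2-(4-isopropoxyphenyl)-4-oxo-4H-chromen-3-yl]phenyl}-1-[4-methoxy-2,6-bis(methoxymethoxy)phenyl]prop-2-yn-1-one | COCOc1cc(OC)cc(OCOC)c1C(=O)C#Cc1ccc(OC(C)C)c(-c2c(-c3ccc(OC(C)C)cc3)oc3cc(OC(C)C)cc(OC(C)C)c3c2=O)c1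
F4 | step 9 | 2-iodobenzene-1,3,5-triol | Oc1cc(O)c(I)c(O)c1
F5 | step 9 | 5,7-dihydroxy-2-{4-isopropoxy-3-[5,7-diisopropoxy-2-(4-isopropoxyphenyl)-4-oxo-4H-chromen-3-yl]phenyl}-4H-chromen-4-one | Oc1cc(O)c2c(=O)cc(-c3ccc(OC(C)C)c(-c4c(-c5ccc(OC(C)C)cc5)oc5cc(OC(C)C)cc(OC(C)C)c5c4=O)c3)oc2c1
F6 | step 10 | 1-methoxy-3,5-bis{[2-(trimethylsilyl)ethoxy]methoxy}benzene | COc1cc(OCOCC[Si](C)(C)C)cc(OCOCC[Si](C)(C)C)c1
F7 | step 10 | 2-iodo-5-methoxy-1,3-bis{[2-(trimethylsilyl)ethoxy]methoxy}benzene | COc1cc(OCOCC[Si](C)(C)C)c(I)c(OCOCC[Si](C)(C)C)c1
F8 | step 5 | rac-(2R,3S)-3-(5-bromo-2-isopropoxyphenyl)-5,7-diisopropoxy-2-(4-isopropoxyphenyl)chroman-4-one (trans) | O=C1c2c(OC(C)C)cc(OC(C)C)cc2O[C@@H](c2ccc(OC(C)C)cc2)[C@@H]1c1cc(Br)ccc1OC(C)C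
A1 | alternative 1 | 3-[(1Z)-2-(tert-butyldimethylsilyloxy)buta-1,3-dien-1-yl]-5,7-diisopropoxy-2-(4-isopropoxyphenyl)-4H-chromen-4-one | C=C/C(O[Si](C)(C)C(C)(C)C)=C/c1c(-c2ccc(OC(C)C)cc2)oc2cc(OC(C)C)cc(OC(C)C)c2c1=O
A2 | alternative 1 | 2-ethynyl-5-isopropoxy-7-methoxy-4H-chromen-4-one | C#Cc1cc(=O)c2c(OC(C)C)cc(OC)cc2o1
A3 | alternative 1 | 2-{4-(tert-butyldimethylsilyloxy)-3-[5,7-diisopropoxy-2-(4-isopropoxyphenyl)-4-oxo-4H-chromen-3-yl]phenyl}-5-isopropoxy-7-methoxy-4H-chromen-4-one | COc1cc(OC(C)C)c2c(=O)cc(-c3ccc(O[Si](C)(C)C(C)(C)C)c(-c4c(-c5ccc(OC(C)C)cc5)oc5cc(OC(C)C)cc(OC(C)C)c5c4=O)c3)oc2c1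
A4 | alternative 2 | methyl 2-[2-isopropoxy-5-(5-isopropoxy-7-methoxy-4-oxo-4H-chromen-2-yl)phenyl]-3-(4-isopropoxyphenyl)-3-oxopropanoate (racemic) | COC(=O)C(C(=O)c1ccc(OC(C)C)cc1)c1cc(-c2cc(=O)c3c(OC(C)C)cc(OC)cc3o2)ccc1OC(C)C
A5 | alternative 2 | 2-{3-[5,7-dihydroxy-2-(4-isopropoxyphenyl)-4-oxo-4H-chromen-3-yl]-4-isopropoxyphenyl}-5-isopropoxy-7-methoxy-4H-chromen-4-one | COc1cc(OC(C)C)c2c(=O)cc(-c3ccc(OC(C)C)c(-c4c(-c5ccc(OC(C)C)cc5)oc5cc(O)cc(O)c5c4=O)c3)oc2c1
A6 | alternative 3 | 3,5-dimethoxyphenol | COc1cc(O)cc(OC)c1
A7 | alternative 3 | (Z)-3-(3,5-dimethoxyphenoxy)-3-{4-isopropoxy-3-[5,7-diisopropoxy-2-(4-isopropoxyphenyl)-4-oxo-4H-chromen-3-yl]phenyl}prop-2-enoic acid | OC(=O)/C=C(\Oc1cc(OC)cc(OC)c1)c1ccc(OC(C)C)c(-c2c(-c3ccc(OC(C)C)cc3)oc3cc(OC(C)C)cc(OC(C)C)c3c2=O)c1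
A8 | alternative 3 | 5,7-dimethoxy-2-{4-isopropoxy-3-[5,7-diisopropoxy-2-(4-isopropoxyphenyl)-4-oxo-4H-chromen-3-yl]phenyl}-4H-chromen-4-one | COc1cc(OC)c2c(=O)cc(-c3ccc(OC(C)C)c(-c4c(-c5ccc(OC(C)C)cc5)oc5cc(OC(C)C)cc(OC(C)C)c5c4=O)c3)oc2c1
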